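**Strategy.** The route treats ring B's chroman as a masked 2,3-dihydrobenzofuran-3-ol. The C8 isobutyryl carbon and the O1–C2(CH3)2 carbon sit on neighbouring ring atoms (C8/C8a), so they can first be joined as a five-membered carbinol. Generating the tertiary alkoxyl radical cleaves that bond, releasing the aryl isobutyryl ketone and a tertiary α-aryloxy radical at C2. This radical closes 6-endo onto the vinyl group at C4a to forge C2–C3, in a redox-neutral photocatalytic isomerisation. Ring A is built by directed metalations, and the halves are united last by a catalyst-controlled quinone-methide arylation that sets the bridging stereocentre.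

Key step: step 6

Remark: 6-methylheptanal and (R)-2-methylbutanoic acid are taken as purchasable, and the sense of induction in step 14 is assumed to be selectable by choosing the quinine- or the pseudoenantiomeric quinidine-derived squaramide.

**Step 1**
Reactants: 1 2,4,6-trihydroxybenzaldehyde
Product: 2 2,4-bis(benzyloxy)-6-hydroxybenzaldehyde
Conditions: BnBr (2.1 equiv), K2CO3, DMF, 0 °C to rt
Reagents that add atoms: benzyl bromide, BrCc1ccccc1
Why: Williamson etherification should take the 4-OH and one ortho OH, while the last OH is held back by its hydrogen bond to the formyl group.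

**Step 2**
Reactants: 2 2,4-bis(benzyloxy)-6-hydroxybenzaldehyde; 3 tert-butyl 2-bromo-2-methylpropanoate
Product: 4 tert-butyl 2-[3,5-bis(benzyloxy)-2-formylphenoxy]-2-methylpropanoate
Conditions: Cs2CO3, DMF, 70 °C
Reagents that add atoms: none
Why: Williamson-type O-alkylation of the phenoxide by the carbonyl-activated tertiary bromide (the fibrate ether synthesis) should work on this singly ortho-substituted phenol.

**Step 3**
Reactants: 4 tert-butyl 2-[3,5-bis(benzyloxy)-2-formylphenoxy]-2-methylpropanoate
Product: 6 4,6-bis(benzyloxy)-2,2-dimethyl-3-oxo-2,3-dihydro-1-benzofuran-7-carbaldehyde, via carboxylic acid 5 (not isolated)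
Conditions: TFA, CH2Cl2, rt; evaporate; then (CF3CO)2O, CH2Cl2, 0 °C to rt
Reagents that add atoms: none
Why: Acidolysis of the tert-butyl ester followed by intramolecular Friedel–Crafts acylation through the mixed anhydride should close the furanone, because the tether reaches only the one free carbon ortho to the ether oxygen, which three oxygen donors activate.

**Step 4**
Reactants: 6 4,6-bis(benzyloxy)-2,2-dimethyl-3-oxo-2,3-dihydro-1-benzofuran-7-carbaldehyde
Product: 7 4,6-bis(benzyloxy)-7-ethenyl-2,2-dimethyl-1-benzofuran-3(2H)-one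
Conditions: Ph3PCH3Br, KOt-Bu, THF, 0 °C
Reagents that add atoms: methyltriphenylphosphonium bromide, C[P+](c1ccccc1)(c1ccccc1)c1ccccc1.[Br-]
Why: Wittig methylenation should be selective for the aldehyde over the hindered, non-enolisable, donor-deactivated ring ketone.

**Step 5**
Reactants: 7 4,6-bis(benzyloxy)-7-ethenyl-2,2-dimethyl-1-benzofuran-3(2H)-one
Product: 8 rac-4,6-bis(benzyloxy)-7-ethenyl-2,2-dimethyl-3-(propan-2-yl)-2,3-dihydro-1-benzofuran-3-ol
Conditions: i-PrMgCl, anhydrous CeCl3, THF, −78 to 0 °C; aq. NH4Cl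
Reagents that add atoms: isopropylmagnesium chloride, CC(C)[Mg]Cl
Why: Organocerium 1,2-addition to the non-enolisable ketone should outrun β-hydride reduction; the racemic carbinol centre is destroyed in step 6.

**Step 6**
Reactants: 8 rac-4,6-bis(benzyloxy)-7-ethenyl-2,2-dimethyl-3-(propan-2-yl)-2,3-dihydro-1-benzofuran-3-ol
Product: 12 1-[5,7-bis(benzyloxy)-2,2-dimethyl-3,4-dihydro-2H-chromen-8-yl]-2-methylpropan-1-one, via alkoxyl radical 9 (not isolated), via ring-opened C2 radical 10 (not isolated), via benzylic radical 11 (not isolated)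
Conditions: [Ir(dF(CF3)ppy)2(5,5'-d(CF3)bpy)]PF6 (2 mol%), 2,4,6-collidine (1 equiv), 2,4,6-triisopropylbenzenethiol (10 mol%), CH2Cl2 (0.02 M), blue LEDs, rt
Reagents that add atoms: none
Why: The photoexcited trivalent iridium complex should oxidise the trialkoxyarene, and collidine-assisted proton-coupled electron transfer then gives alkoxyl radical 9, whose β-scission breaks the bond between the carbinol carbon and the O–C(CH3)2 carbon to give the aryl isobutyryl ketone and tertiary α-aryloxy radical 10. Radical 10 adds to the terminal carbon of the neighbouring vinyl group, and benzylic radical 11 takes a hydrogen atom from the thiol, whose thiyl radical is reduced back by the reduced photocatalyst, so the step is a net isomerisation. The closest known reactions are the proton-coupled-electron-transfer ring opening of 1-arylcycloalkanols and the derived ring expansions in which the β-scission radical re-adds to an olefin before hydrogen-atom transfer. The chroman ring closes in a 6-endo-trig radical mode, forming the C2–C3 bond. No new stereocentre is formed and the carbinol centre of 8 is erased. Three selectivities are needed: β-scission towards the tertiary oxygen-stabilised radical and not loss of isopropyl (radical stability), 6-endo over 5-exo (attack at the unsubstituted vinyl terminus gives a benzylic radical, whereas 5-exo would attack the aryl-bearing carbon), and cyclisation before hydrogen-atom transfer (low loading of a hindered thiol and high dilution).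

**Step 7**
Reactants: 12 1-[5,7-bis(benzyloxy)-2,2-dimethyl-3,4-dihydro-2H-chromen-8-yl]-2-methylpropan-1-one
Product: 13 1-(5,7-dihydroxy-2,2-dimethyl-3,4-dihydro-2H-chromen-8-yl)-2-methylpropan-1-one
Conditions: H2 (1 atm), 10% Pd/C, EtOAc–MeOH, rt
Reagents that add atoms: none
Why: Hydrogenolysis of both benzyl ethers should leave the chelated, electron-rich aryl ketone and the chroman untouched.

**Step 8**
Reactants: 14 phloroglucinol (used in excess); 15 isoprene
Product: 16 2,2-dimethyl-3,4-dihydro-2H-chromene-5,7-diol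
Conditions: Amberlyst 15, THF–heptane, 65 °C
Reagents that add atoms: none
Why: Acid-catalysed Friedel–Crafts prenylation followed by Markovnikov hydroalkoxylation should give the chroman, and the symmetry of phloroglucinol removes any regiochemical choice.

**Step 9**
Reactants: 16 2,2-dimethyl-3,4-dihydro-2H-chromene-5,7-diol
Product: 17 5,7-bis(methoxymethoxy)-2,2-dimethyl-3,4-dihydro-2H-chromene
Conditions: MOMCl, i-Pr2NEt, CH2Cl2, 0 °C to rt
Reagents that add atoms: chloromethyl methyl ether, COCCl
Why: Standard acetal protection of both free phenols installs the directing groups for the two metalations.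

**Step 10**
Reactants: 17 5,7-bis(methoxymethoxy)-2,2-dimethyl-3,4-dihydro-2H-chromene; 18 6-methylheptanal
Product: 20 rac-1-[5,7-bis(methoxymethoxy)-2,2-dimethyl-3,4-dihydro-2H-chromen-6-yl]-6-methylheptan-1-ol, via aryllithium 19 (not isolated)
Conditions: n-BuLi, TMEDA, THF, 0 °C; then 18, −78 °C to rt; aq. NH4Cl
Reagents that add atoms: none
Why: Directed ortho-metalation should occur at C6, the position between the two MOM ethers, and 1,2-addition to the aldehyde installs the bridge carbon as a racemic carbinol that is planarised again in step 14.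

**Step 11**
Reactants: 21 (R)-2-methylbutanoic acid
Product: 23 (R)-N-methoxy-N,2-dimethylbutanamide, via acyl imidazole 22 (not isolated)
Conditions: CDI, CH2Cl2, rt; then MeNHOMe·HCl, rt
Reagents that add atoms: N,O-dimethylhydroxylamine hydrochloride, CNOC.Cl
Why: Weinreb amide formation through the acyl imidazole is base-free enough to keep the α-stereocentre, which comes from the chiral pool.

**Step 12**
Reactants: 20 rac-1-[5,7-bis(methoxymethoxy)-2,2-dimethyl-3,4-dihydro-2H-chromen-6-yl]-6-methylheptan-1-ol; 23 (R)-N-methoxy-N,2-dimethylbutanamide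
Product: 25 (2R)-1-[6-(1-hydroxy-6-methylheptyl)-5,7-bis(methoxymethoxy)-2,2-dimethyl-3,4-dihydro-2H-chromen-8-yl]-2-methylbutan-1-one (both carbinol epimers), via dilithio species 24 (not isolated)
Conditions: s-BuLi (2.3 equiv), TMEDA, THF, −78 to −30 °C; then 23, −78 to 0 °C; aq. NH4Cl
Reagents that add atoms: none
Why: After O-deprotonation, a second directed ortho-metalation can only take the last ring hydrogen at C8, and Weinreb ketone synthesis through the stable chelated tetrahedral intermediate should deliver the ketone without exposing its α-stereocentre to base.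

**Step 13**
Reactants: 25 (2R)-1-[6-(1-hydroxy-6-methylheptyl)-5,7-bis(methoxymethoxy)-2,2-dimethyl-3,4-dihydro-2H-chromen-8-yl]-2-methylbutan-1-one
Product: 26 (2R)-1-{5,7-dihydroxy-2,2-dimethyl-6-[6-methyl-1-(4-methylbenzenesulfonyl)heptyl]-3,4-dihydro-2H-chromen-8-yl}-2-methylbutan-1-one (both epimers at the sulfonyl-bearing carbon)
Conditions: p-TolSO2Na (5 equiv), 4 M HCl, MeOH–THF, 40 °C
Reagents that add atoms: sodium 4-methylbenzenesulfinate, Cc1ccc(S(=O)[O-])cc1.[Na+]
Why: Acidic acetal cleavage frees both phenols, and the ionised benzylic alcohol should be captured at sulfur by the sulfinic acid (sulfonylalkylation of a phenol) to give a bench-stable quinone-methide precursor on a ring with no free position for self-condensation.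

**Step 14**
Reactants: 26 (2R)-1-{5,7-dihydroxy-2,2-dimethyl-6-[6-methyl-1-(4-methylbenzenesulfonyl)heptyl]-3,4-dihydro-2H-chromen-8-yl}-2-methylbutan-1-one; 13 1-(5,7-dihydroxy-2,2-dimethyl-3,4-dihydro-2H-chromen-8-yl)-2-methylpropan-1-one
Product: 28 CNP0287681.1, via ortho-quinone methide 27 (not isolated)
Conditions: quinine-derived 3,5-bis(trifluoromethyl)anilino squaramide (10 mol%), aq. Na2CO3, CH2Cl2, 0 °C
Reagents that add atoms: none
Why: Base-induced 1,4-elimination of sulfinate should give ortho-quinone methide 27, and the bifunctional hydrogen-bonding catalyst should direct the Friedel–Crafts-type conjugate addition of C6 of 13 (its only free ring carbon) to one face, setting the (R)-configured bridging carbon.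

**Compound list**

1 | 2,4,6-trihydroxybenzaldehyde | O=Cc1c(O)cc(O)cc1O | starting material
2 | 2,4-bis(benzyloxy)-6-hydroxybenzaldehyde | O=Cc1c(O)cc(OCc2ccccc2)cc1OCc1ccccc1 | intermediate
3 | tert-butyl 2-bromo-2-methylpropanoate | CC(C)(Br)C(=O)OC(C)(C)C | starting material
4 | tert-butyl 2-[3,5-bis(benzyloxy)-2-formylphenoxy]-2-methylpropanoate | CC(C)(C)OC(=O)C(C)(C)Oc1cc(OCc2ccccc2)cc(OCc2ccccc2)c1C=O | intermediate
5 | 2-[3,5-bis(benzyloxy)-2-formylphenoxy]-2-methylpropanoic acid (not isolated) | OC(=O)C(C)(C)Oc1cc(OCc2ccccc2)cc(OCc2ccccc2)c1C=O | intermediate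
6 | 4,6-bis(benzyloxy)-2,2-dimethyl-3-oxo-2,3-dihydro-1-benzofuran-7-carbaldehyde | O=Cc1c(OCc2ccccc2)cc(OCc2ccccc2)c2c1OC(C)(C)C2=O | intermediate
7 | 4,6-bis(benzyloxy)-7-ethenyl-2,2-dimethyl-1-benzofuran-3(2H)-one | C=Cc1c(OCc2ccccc2)cc(OCc2ccccc2)c2c1OC(C)(C)C2=O | intermediate
8 | rac-4,6-bis(benzyloxy)-7-ethenyl-2,2-dimethyl-3-(propan-2-yl)-2,3-dihydro-1-benzofuran-3-ol | C=Cc1c(OCc2ccccc2)cc(OCc2ccccc2)c2c1OC(C)(C)C2(O)C(C)C | intermediate
9 | C3 alkoxyl radical of 8 (not isolated) | C=Cc1c(OCc2ccccc2)cc(OCc2ccccc2)c2c1OC(C)(C)C2([O])C(C)C | intermediate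
10 | 2-{[3,5-bis(benzyloxy)-2-ethenyl-6-(2-methylpropanoyl)phenyl]oxy}propan-2-yl radical (not isolated) | C=Cc1c(OCc2ccccc2)cc(OCc2ccccc2)c(C(=O)C(C)C)c1O[C](C)C | intermediate
11 | 5,7-bis(benzyloxy)-2,2-dimethyl-8-(2-methylpropanoyl)chroman-4-yl radical (not isolated) | CC(C)C(=O)c1c(OCc2ccccc2)cc(OCc2ccccc2)c2c1OC(C)(C)C[CH]2 | intermediate
12 | 1-[5,7-bis(benzyloxy)-2,2-dimethyl-3,4-dihydro-2H-chromen-8-yl]-2-methylpropan-1-one | CC(C)C(=O)c1c(OCc2ccccc2)cc(OCc2ccccc2)c2c1OC(C)(C)CC2 | intermediate
13 | 1-(5,7-dihydroxy-2,2-dimethyl-3,4-dihydro-2H-chromen-8-yl)-2-methylpropan-1-one | CC(C)C(=O)c1c(O)cc(O)c2c1OC(C)(C)CC2 | intermediate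
14 | phloroglucinol (benzene-1,3,5-triol) | Oc1cc(O)cc(O)c1 | starting material
15 | isoprene (2-methylbuta-1,3-diene) | C=CC(C)=C | starting material
16 | 2,2-dimethyl-3,4-dihydro-2H-chromene-5,7-diol | CC1(C)CCc2c(O)cc(O)cc2O1 | intermediate
17 | 5,7-bis(methoxymethoxy)-2,2-dimethyl-3,4-dihydro-2H-chromene | CC1(C)CCc2c(OCOC)cc(OCOC)cc2O1 | intermediate
18 | 6-methylheptanal | CC(C)CCCCC=O | starting material
19 | 6-lithio-5,7-bis(methoxymethoxy)-2,2-dimethyl-3,4-dihydro-2H-chromene (not isolated) | [Li]c1c(OCOC)cc2OC(C)(C)CCc2c1OCOC | intermediate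
20 | rac-1-[5,7-bis(methoxymethoxy)-2,2-dimethyl-3,4-dihydro-2H-chromen-6-yl]-6-methylheptan-1-ol | CC(C)CCCCC(O)c1c(OCOC)cc2OC(C)(C)CCc2c1OCOC | intermediate
21 | (R)-2-methylbutanoic acid | CC[C@@H](C)C(=O)O | starting material
22 | (R)-1-(1H-imidazol-1-yl)-2-methylbutan-1-one (not isolated) | CC[C@@H](C)C(=O)n1ccnc1 | intermediate
23 | (R)-N-methoxy-N,2-dimethylbutanamide | CC[C@@H](C)C(=O)N(C)OC | intermediate
24 | C8,O-dilithio derivative of 20 (not isolated) | CC(C)CCCCC(O[Li])c1c(OCOC)c([Li])c2OC(C)(C)CCc2c1OCOC | intermediate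
25 | (2R)-1-[6-(1-hydroxy-6-methylheptyl)-5,7-bis(methoxymethoxy)-2,2-dimethyl-3,4-dihydro-2H-chromen-8-yl]-2-methylbutan-1-one (both carbinol epimers) | CC[C@@H](C)C(=O)c1c(OCOC)c(C(O)CCCCC(C)C)c(OCOC)c2c1OC(C)(C)CC2 | intermediate
26 | (2R)-1-{5,7-dihydroxy-2,2-dimethyl-6-[6-methyl-1-(4-methylbenzenesulfonyl)heptyl]-3,4-dihydro-2H-chromen-8-yl}-2-methylbutan-1-one (both epimers at the sulfonyl-bearing carbon) | CC[C@@H](C)C(=O)c1c(O)c(C(CCCCC(C)C)S(=O)(=O)c2ccc(C)cc2)c(O)c2c1OC(C)(C)CC2 | intermediate
27 | ortho-quinone methide of ring A: 5-hydroxy-2,2-dimethyl-8-[(2R)-2-methylbutanoyl]-6-(6-methylheptylidene)-3,4-dihydro-2H-chromen-7(6H)-one (not isolated) | CC[C@@H](C)C(=O)C1=C2OC(C)(C)CCC2=C(O)C(=CCCCCC(C)C)C1=O | intermediate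
28 | CNP0287681.1: (2R)-1-{6-[(1R)-1-(5,7-dihydroxy-2,2-dimethyl-8-(2-methylpropanoyl)-3,4-dihydro-2H-chromen-6-yl)-6-methylheptyl]-5,7-dihydroxy-2,2-dimethyl-3,4-dihydro-2H-chromen-8-yl}-2-methylbutan-1-one | CC[C@@H](C)C(=O)c1c(O)c([C@H](CCCCC(C)C)c2c(O)c3c(c(C(=O)C(C)C)c2O)OC(C)(C)CC3)c(O)c2c1OC(C)(C)CC2 | target

**Step count.** Total: 14 steps. Longest linear sequence: 8 steps (steps 1–7, then 14).

**Steps most likely to fail**

Step 6. The ring-opened radical may take a hydrogen atom from the thiol before it cyclises, or the vinylarene radical cation may be diverted into thiol addition or oligomerisation. The fallback sets out from 4 and generates the same kind of tertiary α-aryloxy radical by reductive decarboxylation, a different reaction that closes the same C2–C3 bond. Treatment of 4 with TFA alone would give acid 5, now isolated. Wittig methylenation of its aldehyde with excess ylide would give 2-[3,5-bis(benzyloxy)-2-ethenylphenoxy]-2-methylpropanoic acid F1. Coupling with N-hydroxyphthalimide (DIC, DMAP) would give the redox-active ester 1,3-dioxoisoindolin-2-yl 2-[3,5-bis(benzyloxy)-2-ethenylphenoxy]-2-methylpropanoate F2. Irradiation with [Ru(bpy)3]Cl2, Hantzsch ester and i-Pr2NEt under blue light should effect decarboxylation, 6-endo cyclisation and hydrogen-atom transfer to give 5,7-bis(benzyloxy)-2,2-dimethyl-3,4-dihydro-2H-chromene F3. Friedel–Crafts acylation with isobutyryl chloride and SnCl4 at −40 °C is expected at C8, the position not flanked by two benzyloxy groups, and comes back to the route at 12; this last regiochemistry is less secure than in the main route.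

Step 14. Facial selectivity may be poor because the quinone methide can exist as two carbonyl tautomers and two alkene geometries, and uncatalysed background addition may compete. The fallback sets out from 26 and 13 and gives up catalyst control. Coupling with aq. Na2CO3 and Bu4NBr in CH2Cl2 would give 28 together with its bridge epimer (2R)-1-{6-[(1S)-1-(5,7-dihydroxy-2,2-dimethyl-8-(2-methylpropanoyl)-3,4-dihydro-2H-chromen-6-yl)-6-methylheptyl]-5,7-dihydroxy-2,2-dimethyl-3,4-dihydro-2H-chromen-8-yl}-2-methylbutan-1-one F4. The two are diastereomers because of the fixed acyl stereocentre and would be separated by preparative HPLC on a chiral stationary phase, which comes back to the route at 28.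

Step 12. Deprotonation at C8 may be slow or incomplete next to the lithium alkoxide, lateral metalation at C4 may compete, and the aryllithium may enolise the amide. The fallback sets out from 20 and replaces deprotonation by halogen–metal exchange. NBS in MeCN at 0 °C should brominate the only free ring position to give rac-1-[8-bromo-5,7-bis(methoxymethoxy)-2,2-dimethyl-3,4-dihydro-2H-chromen-6-yl]-6-methylheptan-1-ol F5. n-BuLi (2.2 equiv) at −78 °C would then give the same dilithio species 24 by bromine–lithium exchange, and acylation with 23 comes back to the route at 25.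

**Further compounds**

F1 | step 6 | 2-[3,5-bis(benzyloxy)-2-ethenylphenoxy]-2-methylpropanoic acid | OC(=O)C(C)(C)Oc1cc(OCc2ccccc2)cc(OCc2ccccc2)c1C=C
F2 | step 6 | 1,3-dioxoisoindolin-2-yl 2-[3,5-bis(benzyloxy)-2-ethenylphenoxy]-2-methylpropanoate | O=C(ON1C(=O)c2ccccc2C1=O)C(C)(C)Oc1cc(OCc2ccccc2)cc(OCc2ccccc2)c1C=C
F3 | step 6 | 5,7-bis(benzyloxy)-2,2-dimethyl-3,4-dihydro-2H-chromene | CC1(C)CCc2c(OCc3ccccc3)cc(OCc3ccccc3)cc2O1
F4 | step 14 | bridge epimer of the target: (2R)-1-{6-[(1S)-1-(5,7-dihydroxy-2,2-dimethyl-8-(2-methylpropanoyl)-3,4-dihydro-2H-chromen-6-yl)-6-methylheptyl]-5,7-dihydroxy-2,2-dimethyl-3,4-dihydro-2H-chromen-8-yl}-2-methylbutan-1-one | CC[C@@H](C)C(=O)c1c(O)c([C@@H](CCCCC(C)C)c2c(O)c3c(c(C(=O)C(C)C)c2O)OC(C)(C)CC3)c(O)c2c1OC(C)(C)CC2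
F5 | step 12 | rac-1-[8-bromo-5,7-bis(methoxymethoxy)-2,2-dimethyl-3,4-dihydro-2H-chromen-6-yl]-6-methylheptan-1-ol | CC(C)CCCCC(O)c1c(OCOC)c(Br)c2OC(C)(C)CCc2c1OCOC
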